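**Retrosynthetic overview**
- The target is reached by Pd(0) removal of two allyl ethers, preceded by O-methylation of the one free (chelated) phenol on the orcinol-type ring.
- That ring is obtained by dehydrogenating a 6-aroyl-3-alkoxycyclohexenone, itself the oxidation product of a β-hydroxy ketone.
- Key C–C bond (ketone carbon to the orcinol-type ring): intermolecular aldol addition of the kinetic lithium enolate of 3-(allyloxy)-5-methylcyclohex-2-enone to a fully substituted benzaldehyde.
- The aldehyde comes from 3,5-dimethoxyphenol (chlorination, ortho-formylation, O-allylation); the enone comes from 5-methylcyclohexane-1,3-dione and allyl alcohol.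
- Ring order: the chlorinated ring is bought aromatic; the second carbocycle is bought as the dione and aromatized after the aldol. No ring is made by cyclization.

Assumption: the target has no stereocentre, so it is made as the achiral compound; the stereocentres of 7, 9 and 10 are racemic or mixed and are erased on aromatization.

**Route**

Step 1
Reactants: 1 3,5-dimethoxyphenol
Product: 2 2-chloro-3,5-dimethoxyphenol
Conditions: SO2Cl2 (1.0 equiv), CHCl3, 0 °C to rt; chromatography to remove the 4-chloro isomer
Reagents that add atoms: sulfuryl chloride, O=S(=O)(Cl)Cl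
Why: Electrophilic aromatic chlorination of the strongly activated phenol gives the 2-chloro (ortho to OH) isomer as the major monochloride, separable from the minor 4-chloro isomer.

Step 2
Reactants: 2 2-chloro-3,5-dimethoxyphenol
Product: 4 3-chloro-2-hydroxy-4,6-dimethoxybenzaldehyde, via magnesium-bound salicyl alcohol 3 (not isolated)
Conditions: MgCl2 (anhydrous), Et3N, (CH2O)n, MeCN, reflux; then 1 M HCl
Reagents that add atoms: paraformaldehyde (formaldehyde), C=O
Why: Magnesium-phenoxide-directed ortho-formylation (Casnati–Skattebøl) delivers formaldehyde only to the single free ortho position, and the resulting benzylic alkoxide is oxidized in situ by a second formaldehyde (Oppenauer-type hydride transfer).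

Step 3
Reactants: 4 3-chloro-2-hydroxy-4,6-dimethoxybenzaldehyde
Product: 5 2-(allyloxy)-3-chloro-4,6-dimethoxybenzaldehyde
Conditions: allyl bromide, K2CO3, DMF, 50 °C
Reagents that add atoms: allyl bromide, C=CCBr
Why: Williamson etherification masks the phenol, which would otherwise quench the enolate and deactivate the aldehyde, with a group removable later without touching ArCl, ArOMe or the ketone.

Step 4
Reactants: 6 5-methylcyclohexane-1,3-dione
Product: 7 3-(allyloxy)-5-methylcyclohex-2-en-1-one (racemic)
Conditions: allyl alcohol, TsOH·H2O (cat.), benzene, reflux, Dean–Stark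
Reagents that add atoms: allyl alcohol, OCC=C
Why: Acid-catalysed vinylogous esterification of the symmetrical dione, driven by azeotropic water removal, gives a single regioisomer whose C5 stereocentre is racemic and later erased.

Step 5
Reactants: 7 3-(allyloxy)-5-methylcyclohex-2-en-1-one; 5 2-(allyloxy)-3-chloro-4,6-dimethoxybenzaldehyde
Product: 9 3-(allyloxy)-6-{[2-(allyloxy)-3-chloro-4,6-dimethoxyphenyl](hydroxy)methyl}-5-methylcyclohex-2-en-1-one (racemic diastereomer mixture), via kinetic lithium enolate 8 (not isolated)
Conditions: LDA (commercial solution, 1.25 equiv), THF, −78 °C, 45 min; then 5 (1.0 equiv), −78 °C, 1 h; AcOH quench at −78 °C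
Reagents that add atoms: none
Why: Stork–Danheiser kinetic α'-deprotonation followed by intermolecular aldol addition to the non-enolizable aldehyde forms the central C–C bond, and the new C6 and carbinol stereocentres are left uncontrolled because both are destroyed in steps 6–7.

Step 6
Reactants: 9 aldol adduct (diastereomer mixture)
Product: 10 3-(allyloxy)-6-[2-(allyloxy)-3-chloro-4,6-dimethoxybenzoyl]-5-methylcyclohex-2-en-1-one (racemic; largely enolized)
Conditions: Dess–Martin periodinane (1.3 equiv), CH2Cl2, 0 °C to rt; aq. NaHCO3/Na2S2O3 work-up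
Reagents that add atoms: none
Why: Dess–Martin oxidation converts β-hydroxy ketones to β-diketones under mild non-basic conditions that avoid retro-aldol cleavage and leave the allyl ethers and vinylogous ester intact.

Step 7
Reactants: 10 β-diketone
Product: 11 [2-(allyloxy)-3-chloro-4,6-dimethoxyphenyl][4-(allyloxy)-2-hydroxy-6-methylphenyl]methanone
Conditions: DDQ (1.2 equiv), 1,4-dioxane, 80 °C
Reagents that add atoms: none
Why: The ring-enol tautomer of 10 is a 1,3-cyclohexadiene, so DDQ dehydrogenation (hydride abstraction then proton loss) aromatizes it to the chelated o-hydroxybenzophenone and removes the last stereocentre.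

Step 8
Reactants: 11 phenol
Product: 12 [2-(allyloxy)-3-chloro-4,6-dimethoxyphenyl][4-(allyloxy)-2-methoxy-6-methylphenyl]methanone
Conditions: MeI, K2CO3, DMF, 50 °C
Reagents that add atoms: iodomethane, CI
Why: Williamson O-methylation is unambiguous because the hydrogen-bonded 2-OH of the new ring is the only free hydroxyl in 11.

Step 9
Reactants: 12 bis-allyl ether
Product: 13 (3-chloro-2-hydroxy-4,6-dimethoxyphenyl)(4-hydroxy-2-methoxy-6-methylphenyl)methanone (target)
Conditions: Pd(PPh3)4 (5 mol%), morpholine (10 equiv), THF, rt
Reagents that add atoms: none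
Why: Tsuji–Trost deallylation via π-allylpalladium intermediates, with morpholine as allyl acceptor, frees both phenols under neutral conditions that do not affect the aryl chloride, the methyl ethers or the diaryl ketone.

**Compound list**
1 | 3,5-dimethoxyphenol | COc1cc(O)cc(OC)c1 | starting material
2 | 2-chloro-3,5-dimethoxyphenol | COc1cc(OC)c(Cl)c(O)c1 | intermediate
3 | 2-chloro-6-(hydroxymethyl)-3,5-dimethoxyphenol (held as its magnesium phenoxide in the flask; not isolated) | COc1cc(OC)c(CO)c(O)c1Cl | intermediate
4 | 3-chloro-2-hydroxy-4,6-dimethoxybenzaldehyde | COc1cc(OC)c(C=O)c(O)c1Cl | intermediate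
5 | 2-(allyloxy)-3-chloro-4,6-dimethoxybenzaldehyde | COc1cc(OC)c(C=O)c(OCC=C)c1Cl | intermediate
6 | 5-methylcyclohexane-1,3-dione | CC1CC(=O)CC(=O)C1 | starting material
7 | 3-(allyloxy)-5-methylcyclohex-2-en-1-one (racemic) | CC1CC(=O)C=C(OCC=C)C1 | intermediate
8 | lithium 5-(allyloxy)-3-methylcyclohexa-1,5-dien-1-olate (kinetic C6 enolate of 7; not isolated) | [Li+].CC1CC(OCC=C)=CC([O-])=C1 | intermediate
9 | 3-(allyloxy)-6-{[2-(allyloxy)-3-chloro-4,6-dimethoxyphenyl](hydroxy)methyl}-5-methylcyclohex-2-en-1-one (racemic diastereomer mixture) | COc1cc(OC)c(C(O)C2C(C)CC(OCC=C)=CC2=O)c(OCC=C)c1Cl | intermediate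
10 | 3-(allyloxy)-6-[2-(allyloxy)-3-chloro-4,6-dimethoxybenzoyl]-5-methylcyclohex-2-en-1-one (racemic) | COc1cc(OC)c(C(=O)C2C(C)CC(OCC=C)=CC2=O)c(OCC=C)c1Cl | intermediate
11 | [2-(allyloxy)-3-chloro-4,6-dimethoxyphenyl][4-(allyloxy)-2-hydroxy-6-methylphenyl]methanone | COc1cc(OC)c(C(=O)c2c(C)cc(OCC=C)cc2O)c(OCC=C)c1Cl | intermediate
12 | [2-(allyloxy)-3-chloro-4,6-dimethoxyphenyl][4-(allyloxy)-2-methoxy-6-methylphenyl]methanone | COc1cc(OC)c(C(=O)c2c(C)cc(OCC=C)cc2OC)c(OCC=C)c1Cl | intermediate
13 | (3-chloro-2-hydroxy-4,6-dimethoxyphenyl)(4-hydroxy-2-methoxy-6-methylphenyl)methanone (achiral) | COc1cc(OC)c(C(=O)c2c(C)cc(O)cc2OC)c(O)c1Cl | target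

**Totals**
Total step count: 9. Longest linear sequence: 8 steps (1 → 2 → 4 → 5 → 9 → 10 → 11 → 12 → 13).

**Three steps most likely to fail, with fallbacks**

Step 1 (regioselectivity of chlorination; 4-chloro and dichloro by-products). The fallback sets out from 1 and comes back at 2, replacing electrophilic chlorination by directed ortho-metalation. Compound 1 is carbamoylated (Et2NCOCl, NaH, THF) to 3,5-dimethoxyphenyl N,N-diethylcarbamate F1. F1 is lithiated with s-BuLi/TMEDA in THF at −78 °C at the position flanked by the carbamate and a methoxy group, and quenched cold with C2Cl6 to give 2-chloro-3,5-dimethoxyphenyl N,N-diethylcarbamate F2. Hydrolysis with NaOH in refluxing EtOH then returns phenol 2.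

Step 5 (retro-aldol or sluggish addition to the hindered, electron-rich aldehyde). The fallback sets out from 7 and comes back at 9, replacing the lithium aldol by a Lewis-acid Mukaiyama aldol. Enolate 8, generated from 7 as before, is trapped with TMSCl to give {[5-(allyloxy)-3-methylcyclohexa-1,5-dien-1-yl]oxy}trimethylsilane F3, a cyclic Danishefsky-type diene. F3 is added to aldehyde 5 with BF3·OEt2 in CH2Cl2 at −78 °C and reacts at the same C6 terminus, giving 9 after aqueous work-up without ever forming a basic aldolate.

Step 7 (incomplete or unselective DDQ dehydrogenation). The fallback sets out from 10 and comes back at 11, replacing hydride abstraction by α-selenation and selenoxide elimination. The sodium enolate of 10 (NaH, THF, 0 °C) is treated with PhSeCl to give 3-(allyloxy)-6-[2-(allyloxy)-3-chloro-4,6-dimethoxybenzoyl]-5-methyl-6-(phenylselanyl)cyclohex-2-en-1-one F4. Oxidation with 30% H2O2 in CH2Cl2 (0 °C to rt) triggers syn-elimination toward C5–H, and the resulting cyclohexadienone tautomerizes to phenol 11.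

**Further compounds**
F1 | step 1 | 3,5-dimethoxyphenyl N,N-diethylcarbamate | CCN(CC)C(=O)Oc1cc(OC)cc(OC)c1
F2 | step 1 | 2-chloro-3,5-dimethoxyphenyl N,N-diethylcarbamate | CCN(CC)C(=O)Oc1cc(OC)cc(OC)c1Cl
F3 | step 5 | {[5-(allyloxy)-3-methylcyclohexa-1,5-dien-1-yl]oxy}trimethylsilane (racemic) | CC1CC(OCC=C)=CC(O[Si](C)(C)C)=C1
F4 | step 7 | 3-(allyloxy)-6-[2-(allyloxy)-3-chloro-4,6-dimethoxybenzoyl]-5-methyl-6-(phenylselanyl)cyclohex-2-en-1-one (racemic diastereomer mixture) | COc1cc(OC)c(C(=O)C2([Se]c3ccccc3)C(C)CC(OCC=C)=CC2=O)c(OCC=C)c1Cl
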